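**Plan**
1. Retrosynthesis: the methacrylate and two silyl ethers are removed, then the ring bond C7–C8 is cut. The unit O–C8–C7–C11=C13 is a homoallylic alcohol whose allyl part (C7, C11, C13) lies inside the α-methylene-γ-lactone, i.e. the retron of an aldehyde allylation by a 3-(bromomethyl)butenolide.
2. Further cuts: the butenolide C7=C11 (ring-closing metathesis) and its ester C–O, the C6–alkenyl bond (addition to a C6 enal), C3–C4 (B-alkyl Suzuki coupling to 4-bromofuran-2(5H)-one) and C10–C1 (auxiliary-controlled allylation).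
3. Forward: an Evans fragment (C8–C10, C14, C1–C3) is coupled to the bromofuranone, whose ring fixes the C4=C5 geometry. That ring is opened to a Weinreb amide, reduced to the enal and alkenylated at C6.
4. Ring order: the lactone is made first, as a 3-(bromomethyl)butenolide, by esterification and metathesis. The ten-membered carbocycle is closed last by CrCl2-mediated intramolecular allylation, which also creates the exocyclic methylene.
5. Stereochemistry: C10 from the (R)-benzyloxazolidinone; C6 from the (+)-MIB-catalysed alkenylzinc addition; C7 from C6 (bond formation anti to the side chain, trans-lactone); C8 from the chair transition state of the allylation; C4=C5 from the temporary furanone ring.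
6. End game: methacrylation of the C8 hydroxyl and desilylation with HF·pyridine.

Key step: step 14

Remark: germacrane numbering is used (lactone oxygen on C6, C7 bears the lactone carbon C11, methacrylate on C8, CH2OH groups C14 on C10 and C15 on C4); the ring alkene C4=C5 has C3 and C6 trans, which is Z by the CIP rules because of the CH2OH group.

**Step 1**
Reactants: 1 methyl 4,4-dimethoxybutanoate
Product: 2 sodium 4,4-dimethoxybutanoate
Conditions: NaOH (1.0 equiv), MeOH/H2O, 23 °C; evaporate, dry azeotropically with toluene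
Reagents that add atoms: sodium hydroxide, [Na+].[OH-]
Why: Ester saponification under basic conditions leaves the acid-labile dimethyl acetal intact and gives the carboxylate salt in the form needed for anhydride formation.

**Step 2**
Reactants: 2 sodium 4,4-dimethoxybutanoate; 3 (R)-4-benzyloxazolidin-2-one
Product: 5 (R)-4-benzyl-3-(4,4-dimethoxybutanoyl)oxazolidin-2-one, via mixed pivalic anhydride 4 (not isolated)
Conditions: PivCl, THF, 0 °C; then 3, LiCl, Et3N, 0 → 23 °C
Reagents that add atoms: pivaloyl chloride, CC(C)(C)C(=O)Cl (pivaloyl group in intermediate 4 only)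
Why: N-acylation of the oxazolidinone through a mixed pivalic anhydride should occur at the less hindered carbonyl and needs no acidic activation that would endanger the acetal.

**Step 3**
Reactants: 5 (R)-4-benzyl-3-(4,4-dimethoxybutanoyl)oxazolidin-2-one
Product: 7 (R)-4-benzyl-3-[(R)-2-(2,2-dimethoxyethyl)pent-4-enoyl]oxazolidin-2-one, via sodium Z-enolate 6 (not isolated)
Conditions: NaN(SiMe3)2, THF, −78 °C; allyl iodide, −78 → −45 °C
Reagents that add atoms: allyl iodide, C=CCI; sodium bis(trimethylsilyl)amide, C[Si](C)(C)[N-][Si](C)(C)C.[Na+] (sodium in intermediate 6 only)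
Why: Evans asymmetric alkylation, in which the chelated Z-enolate should be allylated on the face opposite the benzyl group of the (R)-auxiliary, setting the future C10 stereocentre (R).

**Step 4**
Reactants: 7 (R)-4-benzyl-3-[(R)-2-(2,2-dimethoxyethyl)pent-4-enoyl]oxazolidin-2-one
Product: 8 (R)-2-(2,2-dimethoxyethyl)pent-4-en-1-ol
Conditions: LiBH4, MeOH (1 equiv), Et2O, 0 °C
Reagents that add atoms: none
Why: Reductive cleavage of the N-acyl oxazolidinone with LiBH4 should give the primary alcohol (C14) without touching the stereocentre, the alkene or the acetal, and returns the auxiliary.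

**Step 5**
Reactants: 8 (R)-2-(2,2-dimethoxyethyl)pent-4-en-1-ol
Product: 9 (R)-tert-butyl{[2-(2,2-dimethoxyethyl)pent-4-en-1-yl]oxy}dimethylsilane
Conditions: TBSCl, imidazole, CH2Cl2, 0 → 23 °C
Reagents that add atoms: tert-butyldimethylsilyl chloride, CC(C)(C)[Si](C)(C)Cl
Why: Standard silylation of a primary alcohol protects C14–OH up to the last step.

**Step 6**
Reactants: 9 (R)-tert-butyl{[2-(2,2-dimethoxyethyl)pent-4-en-1-yl]oxy}dimethylsilane; 10 4-bromofuran-2(5H)-one
Product: 12 (R)-4-(4-{[(tert-butyldimethylsilyl)oxy]methyl}-6,6-dimethoxyhexyl)furan-2(5H)-one, via B-alkyl-9-BBN adduct 11 (not isolated)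
Conditions: 9-BBN-H, THF, 23 °C; then 10, Pd(dppf)Cl2 (5 mol %), aq K3PO4, DMF, 23 → 50 °C
Reagents that add atoms: 9-borabicyclo[3.3.1]nonane, B1C2CCCC1CCC2 (boron in intermediate 11 only)
Why: Anti-Markovnikov hydroboration followed by B-alkyl Suzuki–Miyaura coupling with the vinylogous acyl bromide should form C3–C4, and the furanone ring holds the C15 oxygen and the C6 carbonyl cis on C4=C5, so the alkene geometry is fixed by a temporary ring.

**Step 7**
Reactants: 12 (R)-4-(4-{[(tert-butyldimethylsilyl)oxy]methyl}-6,6-dimethoxyhexyl)furan-2(5H)-one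
Product: 13 (R,Z)-7-{[(tert-butyldimethylsilyl)oxy]methyl}-3-(hydroxymethyl)-N,9,9-trimethoxy-N-methylnon-2-enamide
Conditions: MeNH(OMe)·HCl, Me3Al, CH2Cl2, 0 → 23 °C; aq potassium sodium tartrate
Reagents that add atoms: N,O-dimethylhydroxylamine hydrochloride, CNOC.Cl
Why: Aluminium-amide aminolysis of the lactone (Weinreb amide formation) should open the temporary ring with retention of the Z-alkene, freeing C15–OH and placing C6 at the Weinreb amide level.

**Step 8**
Reactants: 13 (R,Z)-7-{[(tert-butyldimethylsilyl)oxy]methyl}-3-(hydroxymethyl)-N,9,9-trimethoxy-N-methylnon-2-enamide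
Product: 14 (R,Z)-3,7-bis{[(tert-butyldimethylsilyl)oxy]methyl}-N,9,9-trimethoxy-N-methylnon-2-enamide
Conditions: TBSCl, imidazole, CH2Cl2, 0 °C, directly after step 7
Reagents that add atoms: tert-butyldimethylsilyl chloride, CC(C)(C)[Si](C)(C)Cl
Why: Prompt silylation of the primary allylic alcohol prevents relactonisation and protects C15–OH to the end.

**Step 9**
Reactants: 14 (R,Z)-3,7-bis{[(tert-butyldimethylsilyl)oxy]methyl}-N,9,9-trimethoxy-N-methylnon-2-enamide
Product: 15 (R,Z)-3,7-bis{[(tert-butyldimethylsilyl)oxy]methyl}-9,9-dimethoxynon-2-enal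
Conditions: iBu2AlH, THF, −78 °C; aq potassium sodium tartrate, 0 °C; used without delay
Reagents that add atoms: none
Why: Reduction of an α,β-unsaturated Weinreb amide with iBu2AlH should stop at the aldehyde, and the low temperature keeps the Z-enal from isomerising.

**Step 10**
Reactants: 15 (R,Z)-3,7-bis{[(tert-butyldimethylsilyl)oxy]methyl}-9,9-dimethoxynon-2-enal
Product: 16 (5E,7R,8Z,13R)-9,13-bis{[(tert-butyldimethylsilyl)oxy]methyl}-15,15-dimethoxypentadeca-5,8-dien-7-ol
Conditions: 1-hexyne, Cy2BH, toluene, 0 → 23 °C; Me2Zn, −78 °C; (+)-MIB [(2R)-3-exo-morpholinoisoborneol] (5 mol %); 15, −30 → −10 °C; then H2O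
Reagents that add atoms: 1-hexyne, C#CCCCC
Why: Catalytic asymmetric alkenylzinc addition (alkyne hydroboration, boron-to-zinc transmetalation, amino-alcohol-catalysed 1,2-addition), in which the (+)-MIB–zinc complex should deliver the E-hexenyl group to the Re face of the enal and so set C6 (R here, S in the target after the priority change), the hexenyl group serving as the alkene partner for metathesis.

**Step 11**
Reactants: 16 (5E,7R,8Z,13R)-9,13-bis{[(tert-butyldimethylsilyl)oxy]methyl}-15,15-dimethoxypentadeca-5,8-dien-7-ol; 17 2-(bromomethyl)prop-2-enoic acid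
Product: 18 (5E,7R,8Z,13R)-9,13-bis{[(tert-butyldimethylsilyl)oxy]methyl}-15,15-dimethoxypentadeca-5,8-dien-7-yl 2-(bromomethyl)prop-2-enoate
Conditions: DCC, DMAP (5 mol %), CH2Cl2, −20 → 0 °C
Reagents that add atoms: none
Why: Steglich esterification acylates the secondary alcohol at oxygen, so C6 is not touched, and the low DMAP loading and temperature limit attack on the allylic bromide.

**Step 12**
Reactants: 18 (5E,7R,8Z,13R)-9,13-bis{[(tert-butyldimethylsilyl)oxy]methyl}-15,15-dimethoxypentadeca-5,8-dien-7-yl 2-(bromomethyl)prop-2-enoate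
Product: 19 (S)-3-(bromomethyl)-5-[(R,Z)-2,6-bis{[(tert-butyldimethylsilyl)oxy]methyl}-8,8-dimethoxyoct-1-en-1-yl]furan-2(5H)-one
Conditions: second-generation Grubbs catalyst RuCl2(=CHPh)(PCy3)(H2IMes) (5 mol %), CH2Cl2 (5 mM), 40 °C
Reagents that add atoms: none
Why: Ring-closing metathesis between the acrylate and the E-disubstituted alkene should close the butenolide (the lactone ring, made first) with loss of the hexenyl residue, the trisubstituted C4=C5 alkene being too hindered to compete.

**Step 13**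
Reactants: 19 (S)-3-(bromomethyl)-5-[(R,Z)-2,6-bis{[(tert-butyldimethylsilyl)oxy]methyl}-8,8-dimethoxyoct-1-en-1-yl]furan-2(5H)-one
Product: 20 (3R,7Z)-8-[(S)-4-(bromomethyl)-5-oxo-2,5-dihydrofuran-2-yl]-3,7-bis{[(tert-butyldimethylsilyl)oxy]methyl}oct-7-enal
Conditions: SiO2, 10% aq oxalic acid, CH2Cl2, 23 °C
Reagents that add atoms: water, O
Why: Mild heterogeneous acetal hydrolysis on wet acidic silica should unmask the C8 aldehyde while the primary silyl ethers, the allylic bromide and the base-sensitive C6 stereocentre are left alone.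

**Step 14**
Reactants: 20 (3R,7Z)-8-[(S)-4-(bromomethyl)-5-oxo-2,5-dihydrofuran-2-yl]-3,7-bis{[(tert-butyldimethylsilyl)oxy]methyl}oct-7-enal
Product: 23 (3aS,4R,6R,10Z,11aS)-6,10-bis{[(tert-butyldimethylsilyl)oxy]methyl}-4-hydroxy-3-methylidene-3a,4,5,6,7,8,9,11a-octahydrocyclodeca[b]furan-2(3H)-one, via allylchromium dichloride 21 (not isolated), via chromium alkoxide 22 (not isolated)
Conditions: CrCl2 (8 equiv), THF/DMF, 23 °C, syringe-pump addition of 20 over 12 h (final 2 mM); then H2O
Reagents that add atoms: chromium dichloride, Cl[Cr]Cl (chromium and chloride in intermediates 21 and 22 only)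
Why: CrCl2 reduces the allylic C–Br bond by two one-electron transfers to the allylchromium 21, whose allyl unit C13–C11=C7 is built into the butenolide; it adds through its γ-carbon C7 to the C8 aldehyde (SE2′) in a six-membered chair transition state (Zimmerman–Traxler), moving the double bond to the exocyclic C11=C13 position and giving the alkoxide 22, which water releases as 23. The closest known reaction types are the Nozaki–Hiyama–Kishi/Barbier macrocyclisation of allylic bromides onto aldehydes used for ten-membered germacrane rings and the intermolecular Barbier allylation of aldehydes with 3-(bromomethyl)furan-2(5H)-ones. The ten-membered carbocycle is closed by the C7–C8 bond in a 10-exo-trig attack on the aldehyde carbonyl, the lactone ring being already in place. C7 is controlled by C6, since the aldehyde is expected to bond to the butenolide face opposite the C5 alkenyl substituent, which gives the trans-fused lactone (H6 and H7 trans). C8 is controlled by the chair transition state, in which the ring holds C6 trans to the CH2Cr group (an E-type γ-substituted allylmetal) and the tether on the aldehyde sits equatorial, so that the C8–O and C7–C6 bonds come out anti (8R with 7S). The step needs intramolecular over intermolecular allylation, secured by slow addition at high dilution and by the preformed trans C4=C5 alkene that turns the chain back towards C7, and γ- over α-attack, which is intrinsic to the allylchromium and is the only mode that closes a ten- rather than a twelve-membered ring.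

**Step 15**
Reactants: 23 (3aS,4R,6R,10Z,11aS)-6,10-bis{[(tert-butyldimethylsilyl)oxy]methyl}-4-hydroxy-3-methylidene-3a,4,5,6,7,8,9,11a-octahydrocyclodeca[b]furan-2(3H)-one
Product: 24 (3aS,4R,6R,10Z,11aS)-6,10-bis{[(tert-butyldimethylsilyl)oxy]methyl}-3-methylidene-2-oxo-2,3,3a,4,5,6,7,8,9,11a-decahydrocyclodeca[b]furan-4-yl 2-methylprop-2-enoate
Conditions: methacrylic anhydride, Et3N, DMAP (10 mol %), CH2Cl2, 0 → 23 °C
Reagents that add atoms: methacrylic anhydride, CC(=C)C(=O)OC(=O)C(C)=C
Why: DMAP-catalysed acylation of the only free hydroxyl (C8) with the anhydride proceeds at oxygen with retention and should outrun base-induced translactonisation.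

**Step 16**
Reactants: 24 (3aS,4R,6R,10Z,11aS)-6,10-bis{[(tert-butyldimethylsilyl)oxy]methyl}-3-methylidene-2-oxo-2,3,3a,4,5,6,7,8,9,11a-decahydrocyclodeca[b]furan-4-yl 2-methylprop-2-enoate
Product: 25 (3aS,4R,6R,10Z,11aS)-6,10-bis(hydroxymethyl)-3-methylidene-2-oxo-2,3,3a,4,5,6,7,8,9,11a-decahydrocyclodeca[b]furan-4-yl 2-methylprop-2-enoate
Conditions: HF·pyridine, pyridine, THF, 0 → 23 °C
Reagents that add atoms: none
Why: Buffered HF·pyridine desilylation should remove both primary silyl ethers under mildly acidic, non-nucleophilic conditions that spare the methacrylate and the α-methylene lactone and do not promote acyl migration.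

**Compound list**
1 | methyl 4,4-dimethoxybutanoate | COC(=O)CCC(OC)OC | starting material
2 | sodium 4,4-dimethoxybutanoate | [Na+].[O-]C(=O)CCC(OC)OC | intermediate
3 | (R)-4-benzyloxazolidin-2-one | O=C1N[C@H](Cc2ccccc2)CO1 | starting material
4 | 4,4-dimethoxybutanoic pivalic anhydride | COC(OC)CCC(=O)OC(=O)C(C)(C)C | intermediate
5 | (R)-4-benzyl-3-(4,4-dimethoxybutanoyl)oxazolidin-2-one | COC(OC)CCC(=O)N1[C@H](Cc2ccccc2)COC1=O | intermediate
6 | sodium Z-enolate of 5 | COC(OC)C/C=C(\[O-])N1[C@H](Cc2ccccc2)COC1=O.[Na+] | intermediate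
7 | (R)-4-benzyl-3-[(R)-2-(2,2-dimethoxyethyl)pent-4-enoyl]oxazolidin-2-one | COC(OC)C[C@@H](CC=C)C(=O)N1[C@H](Cc2ccccc2)COC1=O | intermediate
8 | (R)-2-(2,2-dimethoxyethyl)pent-4-en-1-ol | COC(OC)C[C@@H](CC=C)CO | intermediate
9 | (R)-tert-butyl{[2-(2,2-dimethoxyethyl)pent-4-en-1-yl]oxy}dimethylsilane | COC(OC)C[C@@H](CC=C)CO[Si](C)(C)C(C)(C)C | intermediate
10 | 4-bromofuran-2(5H)-one | BrC1=CC(=O)OC1 | starting material
11 | 9-[(R)-4-{[(tert-butyldimethylsilyl)oxy]methyl}-6,6-dimethoxyhexyl]-9-borabicyclo[3.3.1]nonane | COC(OC)C[C@@H](CCCB1C2CCCC1CCC2)CO[Si](C)(C)C(C)(C)C | intermediate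
12 | (R)-4-(4-{[(tert-butyldimethylsilyl)oxy]methyl}-6,6-dimethoxyhexyl)furan-2(5H)-one | COC(OC)C[C@@H](CCCC1=CC(=O)OC1)CO[Si](C)(C)C(C)(C)C | intermediate
13 | (R,Z)-7-{[(tert-butyldimethylsilyl)oxy]methyl}-3-(hydroxymethyl)-N,9,9-trimethoxy-N-methylnon-2-enamide | COC(OC)C[C@@H](CCC/C(CO)=C/C(=O)N(C)OC)CO[Si](C)(C)C(C)(C)C | intermediate
14 | (R,Z)-3,7-bis{[(tert-butyldimethylsilyl)oxy]methyl}-N,9,9-trimethoxy-N-methylnon-2-enamide | COC(OC)C[C@@H](CCC/C(CO[Si](C)(C)C(C)(C)C)=C/C(=O)N(C)OC)CO[Si](C)(C)C(C)(C)C | intermediate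
15 | (R,Z)-3,7-bis{[(tert-butyldimethylsilyl)oxy]methyl}-9,9-dimethoxynon-2-enal | COC(OC)C[C@@H](CCC/C(CO[Si](C)(C)C(C)(C)C)=C/C=O)CO[Si](C)(C)C(C)(C)C | intermediate
16 | (5E,7R,8Z,13R)-9,13-bis{[(tert-butyldimethylsilyl)oxy]methyl}-15,15-dimethoxypentadeca-5,8-dien-7-ol | COC(OC)C[C@@H](CCC/C(CO[Si](C)(C)C(C)(C)C)=C/[C@H](O)/C=C/CCCC)CO[Si](C)(C)C(C)(C)C | intermediate
17 | 2-(bromomethyl)prop-2-enoic acid | OC(=O)C(=C)CBr | starting material
18 | (5E,7R,8Z,13R)-9,13-bis{[(tert-butyldimethylsilyl)oxy]methyl}-15,15-dimethoxypentadeca-5,8-dien-7-yl 2-(bromomethyl)prop-2-enoate | COC(OC)C[C@@H](CCC/C(CO[Si](C)(C)C(C)(C)C)=C/[C@H](OC(=O)C(=C)CBr)/C=C/CCCC)CO[Si](C)(C)C(C)(C)C | intermediate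
19 | (S)-3-(bromomethyl)-5-[(R,Z)-2,6-bis{[(tert-butyldimethylsilyl)oxy]methyl}-8,8-dimethoxyoct-1-en-1-yl]furan-2(5H)-one | COC(OC)C[C@@H](CCC/C(CO[Si](C)(C)C(C)(C)C)=C/[C@@H]1OC(=O)C(CBr)=C1)CO[Si](C)(C)C(C)(C)C | intermediate
20 | (3R,7Z)-8-[(S)-4-(bromomethyl)-5-oxo-2,5-dihydrofuran-2-yl]-3,7-bis{[(tert-butyldimethylsilyl)oxy]methyl}oct-7-enal | O=CC[C@@H](CCC/C(CO[Si](C)(C)C(C)(C)C)=C/[C@@H]1OC(=O)C(CBr)=C1)CO[Si](C)(C)C(C)(C)C | intermediate
21 | allylchromium dichloride of 20 (CrCl2 on the former CH2Br carbon C13) | O=CC[C@@H](CCC/C(CO[Si](C)(C)C(C)(C)C)=C/[C@@H]1OC(=O)C(C[Cr](Cl)Cl)=C1)CO[Si](C)(C)C(C)(C)C | intermediate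
22 | chromium dichloride alkoxide of 23 (Cr on the C8 oxygen) | Cl[Cr](Cl)O[C@@H]1C[C@H](CO[Si](C)(C)C(C)(C)C)CCC/C(CO[Si](C)(C)C(C)(C)C)=C/[C@@H]2OC(=O)C(=C)[C@H]21 | intermediate
23 | (3aS,4R,6R,10Z,11aS)-6,10-bis{[(tert-butyldimethylsilyl)oxy]methyl}-4-hydroxy-3-methylidene-3a,4,5,6,7,8,9,11a-octahydrocyclodeca[b]furan-2(3H)-one | O[C@@H]1C[C@H](CO[Si](C)(C)C(C)(C)C)CCC/C(CO[Si](C)(C)C(C)(C)C)=C/[C@@H]2OC(=O)C(=C)[C@H]21 | intermediate
24 | (3aS,4R,6R,10Z,11aS)-6,10-bis{[(tert-butyldimethylsilyl)oxy]methyl}-3-methylidene-2-oxo-2,3,3a,4,5,6,7,8,9,11a-decahydrocyclodeca[b]furan-4-yl 2-methylprop-2-enoate | C=C(C)C(=O)O[C@@H]1C[C@H](CO[Si](C)(C)C(C)(C)C)CCC/C(CO[Si](C)(C)C(C)(C)C)=C/[C@@H]2OC(=O)C(=C)[C@H]21 | intermediate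
25 | (3aS,4R,6R,10Z,11aS)-6,10-bis(hydroxymethyl)-3-methylidene-2-oxo-2,3,3a,4,5,6,7,8,9,11a-decahydrocyclodeca[b]furan-4-yl 2-methylprop-2-enoate | C=C(C)C(=O)O[C@@H]1C[C@H](CO)CCC/C(CO)=C/[C@@H]2OC(=O)C(=C)[C@H]21 | target

**Count**
Total steps: 16. Longest linear sequence: 16 steps (1 → 25); compounds 3, 10 and 17 are commercial.

**Steps most likely to fail**

1. Step 14 (macrocyclisation). What may go wrong: intermolecular allylation to oligomers; protonolysis or reductive coupling of the allylchromium before it reaches the aldehyde; or bonding on the wrong face, giving the cis-fused lactone or the C8 epimer. Fallback (sets out from 19, returns at 23): the reductive organometallic step is replaced by a closed-shell intramolecular allylboration. Zerovalent-palladium-catalysed allylic borylation of 19 (B2pin2, Pd2(dba)3, DMSO, 23 °C) would give the pinacol allylboronate acetal F1. Acetal hydrolysis as in step 13 would give the allylboronate aldehyde F2. Heating at high dilution (toluene, 80 °C, Sc(OTf)3 as optional catalyst) should close the ring through the same chair arrangement to the borate ester F3, and aqueous work-up would release 23. No reductant is present, so protonolysis and coupling of a metal allyl cannot occur.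

2. Step 10 (alkenylzinc addition). What may go wrong: poor facial selectivity with this Z-configured β,β-disubstituted enal, Z-to-E isomerisation of the enal under Lewis acidic conditions, or competing methyl transfer. Fallback (sets out from 14, returns at 19): the stereocentre is set by ketone reduction instead of C–C bond formation. Vinylmagnesium bromide added to Weinreb amide 14 (THF, −78 → 0 °C) would give the cross-conjugated dienone F4. Corey–Bakshi–Shibata reduction ((S)-2-methyl-CBS-oxazaborolidine, catecholborane, toluene, −78 °C), with the trisubstituted alkenyl group as the large substituent, should give the (R)-vinyl carbinol F5. Steglich esterification with 17 would give the ester F6, and ring-closing metathesis of F6 under the conditions of step 12 rejoins the route at 19.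

3. Step 7 (lactone aminolysis). What may go wrong: deprotonation at the γ-CH2 of the butenolide instead of acyl attack, cleavage of the dimethyl acetal by the Lewis acidic aluminium reagent, or relactonisation of 13 before silylation. Fallback (sets out from 11, returns at 15): the alkene geometry is set by syn-carbometalation of an alkyne instead of by a ring. The B-alkyl-9-BBN 11 would be added to ethyl 4-[(tert-butyldimethylsilyl)oxy]but-2-ynoate under copper catalysis (CuOAc, P(OPh)3, t-BuOK, t-BuOH, dioxane; formal syn-hydroalkylation of the alkynoate) to give the Z-enoate F7 with the silyloxymethyl group already in place. Reduction with iBu2AlH (CH2Cl2, −78 °C) would give the allylic alcohol F8, and MnO2 oxidation returns to enal 15.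

**Further compounds**
F1 | step 14 | (S)-5-[(R,Z)-2,6-bis{[(tert-butyldimethylsilyl)oxy]methyl}-8,8-dimethoxyoct-1-en-1-yl]-3-[(4,4,5,5-tetramethyl-1,3,2-dioxaborolan-2-yl)methyl]furan-2(5H)-one | COC(OC)C[C@@H](CCC/C(CO[Si](C)(C)C(C)(C)C)=C/[C@@H]1OC(=O)C(CB2OC(C)(C)C(C)(C)O2)=C1)CO[Si](C)(C)C(C)(C)C
F2 | step 14 | (3R,7Z)-3,7-bis{[(tert-butyldimethylsilyl)oxy]methyl}-8-{(S)-5-oxo-4-[(4,4,5,5-tetramethyl-1,3,2-dioxaborolan-2-yl)methyl]-2,5-dihydrofuran-2-yl}oct-7-enal | O=CC[C@@H](CCC/C(CO[Si](C)(C)C(C)(C)C)=C/[C@@H]1OC(=O)C(CB2OC(C)(C)C(C)(C)O2)=C1)CO[Si](C)(C)C(C)(C)C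
F3 | step 14 | pinacol borate ester of 23 (boron on the C8 oxygen) | CC1(C)OB(O[C@@H]2C[C@H](CO[Si](C)(C)C(C)(C)C)CCC/C(CO[Si](C)(C)C(C)(C)C)=C/[C@@H]3OC(=O)C(=C)[C@H]32)OC1(C)C
F4 | step 10 | (R,Z)-5,9-bis{[(tert-butyldimethylsilyl)oxy]methyl}-11,11-dimethoxyundeca-1,4-dien-3-one | COC(OC)C[C@@H](CCC/C(CO[Si](C)(C)C(C)(C)C)=C/C(=O)C=C)CO[Si](C)(C)C(C)(C)C
F5 | step 10 | (3R,4Z,9R)-5,9-bis{[(tert-butyldimethylsilyl)oxy]methyl}-11,11-dimethoxyundeca-1,4-dien-3-ol | COC(OC)C[C@@H](CCC/C(CO[Si](C)(C)C(C)(C)C)=C/[C@H](O)C=C)CO[Si](C)(C)C(C)(C)C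
F6 | step 10 | (3R,4Z,9R)-5,9-bis{[(tert-butyldimethylsilyl)oxy]methyl}-11,11-dimethoxyundeca-1,4-dien-3-yl 2-(bromomethyl)prop-2-enoate | COC(OC)C[C@@H](CCC/C(CO[Si](C)(C)C(C)(C)C)=C/[C@H](OC(=O)C(=C)CBr)C=C)CO[Si](C)(C)C(C)(C)C
F7 | step 7 | ethyl (R,Z)-3,7-bis{[(tert-butyldimethylsilyl)oxy]methyl}-9,9-dimethoxynon-2-enoate | COC(OC)C[C@@H](CCC/C(CO[Si](C)(C)C(C)(C)C)=C/C(=O)OCC)CO[Si](C)(C)C(C)(C)C
F8 | step 7 | (R,Z)-3,7-bis{[(tert-butyldimethylsilyl)oxy]methyl}-9,9-dimethoxynon-2-en-1-ol | COC(OC)C[C@@H](CCC/C(CO[Si](C)(C)C(C)(C)C)=C/CO)CO[Si](C)(C)C(C)(C)C
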